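**Plan**

- Labels: bridgeheads C1 (isobutyryl) and C5 (prenyl); two-carbon bridge C2 (ketone)–C3 (carbinol); three-carbon bridge C6H2–C7H(prenyl)–C8Me2; one-carbon bridge C9 (ketone).
- Enabling feature: ring C1–C2–C3–C5–C9 is the five-membered 2-acyl-trione ring of a ring-contracted hop β-acid, and C6–C7–C8 is a second prenyl group of C5 whose Me2C end is bonded to the enolisable carbon C1.
- Retrosynthetic cuts, in order: the side-chain bond at C3 (aldol), the C7–CH2 bond of the C7 prenyl group (radical allylation, then metathesis), then C1–C8 together with C7–I (iodocarbocyclisation). This leaves a gem-diprenyl cyclopentenone that comes from a dearomatised acylphloroglucinol.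
- Forward: arene → three successive C-prenylations, the last dearomatising → five-membered ring by oxidative contraction → C3 carbinol → six-membered ring C1–C9–C5–C6–C7–C8 by C1–C8 closure → C7 prenyl → C3 side chain.
- Stereochemistry: C3 is set by catalyst-controlled ketone reduction and decides which C5 prenyl group cyclises (fixing C5 and C1). C7 is set equatorial by radical allylation, C3 is re-set by exo aldol of its enolate, and the (Z)-alkene comes from Lindlar reduction.

Key step: step 7

Assumption: the target is taken as the open-chain (Z)-γ-hydroxy enone drawn; a five-membered hemiketal tautomer of the side chain, if populated, is regarded as the same compound.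

Remark: CIP descriptors of the bicyclic compounds refer to the labels above; all of them are 1R,3S,5S,7R.

**Route**

Step 1
Reactants: 1 phloroisobutyrophenone; 2 prenyl bromide
Product: 3 3-prenylphloroisobutyrophenone
Conditions: NaOMe (1.0 equiv), MeOH, 0 °C; 2 (1.0 equiv) added slowly to 1 (1.5 equiv, excess recovered)
Reagents that add atoms: none
Why: C-alkylation of the phloroglucinol monoanion by the allylic bromide in a protic solvent (phenolate C-allylation) should stop at the monoprenyl stage when the bromide is added slowly to an excess of 1.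

Step 2
Reactants: 3 3-prenylphloroisobutyrophenone; 2 prenyl bromide
Product: 4 deoxycohumulone
Conditions: NaOMe (1.0 equiv), MeOH, 0 °C; 2 (1.05 equiv)
Reagents that add atoms: none
Why: The second phenolate C-allylation takes the one remaining unsubstituted ring carbon, the only position whose alkylation still allows rearomatisation, and gives the symmetrical diprenyl ketone.

Step 3
Reactants: 4 deoxycohumulone; 2 prenyl bromide
Product: 5 colupulone
Conditions: NaOMe (1.1 equiv), MeOH, −10 °C to rt; 2 (1.1 equiv); dilute aq HCl work-up
Reagents that add atoms: none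
Why: With no free ring CH left, the phenolate is alkylated at one of the two equivalent prenyl-bearing carbons, so the ring is dearomatised to the gem-diprenyl dienone (alkylative dearomatisation of an acylphloroglucinol, the classical entry to hop β-acids).

Step 4
Reactants: 5 colupulone
Product: 6 cohulupone
Conditions: O2 (1 atm), Na2SO3, MeOH, rt
Reagents that add atoms: none
Why: Autoxidation at the mono-prenylated enol carbon is followed by a ring contraction that joins its two ring neighbours and expels that carbon with its prenyl group as 4-methylpent-3-enoic acid (the known oxidative lupulone-to-hulupone contraction), leaving the gem-diprenyl and acyl-bearing carbons untouched.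

Step 5
Reactants: 6 cohulupone
Product: 7 (4S)-3,4-dihydroxy-2-(2-methylpropanoyl)-5,5-bis(3-methylbut-2-en-1-yl)cyclopent-2-en-1-one
Conditions: RuCl(p-cymene)[(S,S)-TsDPEN] (2 mol %), HCO2H/Et3N (5:2), CH2Cl2, rt
Reagents that add atoms: none
Why: Noyori asymmetric transfer hydrogenation should reduce the only carbonyl outside the enolised β-tricarbonyl system (the C3 ketone between the gem-diprenyl carbon and enol carbon C2), the catalyst telling its enantiotopic faces apart by placing the sp2 neighbour next to the arene ligand as with aryl ketones, which for the (S,S) ligand predicts the (S)-carbinol (the mirror-image catalyst is taken if the sense proves opposite).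

Step 6
Reactants: 7 (S)-alcohol
Product: 9 (4S)-3-hydroxy-2-(2-methylpropanoyl)-5,5-bis(3-methylbut-2-en-1-yl)-4-(triethylsilyloxy)cyclopent-2-en-1-one, via bis-silyl enol ether 8 (not isolated)
Conditions: Et3SiOTf (2.5 equiv), 2,6-lutidine, CH2Cl2, −78 to 0 °C; then aq citric acid, THF, rt
Reagents that add atoms: triethylsilyl trifluoromethanesulfonate, CC[Si](CC)(CC)OS(=O)(=O)C(F)(F)F
Why: The silyl triflate silylates both the secondary alcohol and the acidic enol, and the enol silyl ether, being a vinylogous silyl ester, should be hydrolysed selectively by dilute acid (standard silyl ether protection) without touching the C3 stereocentre.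

Step 7
Reactants: 9 silyl ether (ring enol)
Product: 10 bicyclic iodide (C1–C8 bond formed; C7 iodide equatorial; C3 silyloxy exo; C1 isobutyryl; C5 prenyl)
Conditions: I2 (1.3 equiv), KI, KHCO3, THF/H2O, 0 °C to rt, dark; aq Na2S2O3
Reagents that add atoms: iodine, II
Why: Under the bicarbonate buffer iodine adds reversibly to either prenyl alkene of enol 9, and the iodonium ion on the prenyl group trans to the C3 silyloxy group is opened at its Me2C terminus C8 by enol carbon C1, giving the C1–C8 bond and the C7–I bond by anti addition. The closest known reaction type is the iodine/KI/bicarbonate carbocyclisation of prenylated cyclic β-diketone enols that turns the enol carbon into a bridgehead. The six-membered ring C1–C9–C5–C6–C7–C8 closes in a 6-endo-trig, Markovnikov sense through a chair-like array. C5 is fixed by the choice between the two diastereotopic prenyl groups, which the C3 stereocentre controls because closure of the cis prenyl would push the silyloxy group endo beneath the forming bridge; C1 follows because the three-atom bridge can only span one face of the five-membered ring; C7 follows from anti addition within the chair, which leaves iodine equatorial. The step needs carbon rather than oxygen closure and reaction of the trans prenyl group: iodoethers of this strongly acidic enol should be reopened by iodide whereas the C–C bond is not, and the silyloxy group supplies the facial bias. The minor diastereomer from the cis prenyl should be removed by chromatography at this stage, because C3 is planarised later and that isomer would then erode the enantiomeric purity.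

Step 8
Reactants: 10 bicyclic iodide
Product: 11 C7-allyl compound (allyl equatorial)
Conditions: allylSnBu3 (4 equiv), AIBN (0.2 equiv), PhH, 80 °C
Reagents that add atoms: allyltributylstannane, C=CC[Sn](CCCC)(CCCC)CCCC
Why: In this Keck radical allylation the secondary C7 radical should be trapped from the equatorial direction because the axial side faces the C2–C3 bridge, so the allyl group ends up equatorial whatever the iodide configuration, and closure of the radical onto the bridgehead prenyl group is excluded by geometry.

Step 9
Reactants: 11 C7-allyl compound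
Product: 12 C7-prenyl compound
Conditions: second-generation Grubbs catalyst RuCl2(=CHPh)(H2IMes)(PCy3) (10 mol %), 2-methylbut-2-ene/CH2Cl2, 40 °C
Reagents that add atoms: 2-methylbut-2-ene, CC=C(C)C
Why: Olefin cross-metathesis of the terminal alkene with a large excess of 2-methylbut-2-ene gives the trisubstituted prenyl alkene, while the existing prenyl group only undergoes degenerate exchange.

Step 10
Reactants: 13 2-methylbut-3-yn-2-ol
Product: 14 triethyl[(2-methylbut-3-yn-2-yl)oxy]silane
Conditions: Et3SiCl, imidazole, DMF, rt
Reagents that add atoms: chlorotriethylsilane, CC[Si](Cl)(CC)CC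
Why: Imidazole-promoted silylation of the tertiary propargylic alcohol (standard silyl ether formation) masks the hydroxyl for the acetylide and enolate steps.

Step 11
Reactants: 14 silylated alkynol
Product: 17 4-methyl-4-(triethylsilyloxy)pent-2-ynal, via lithium acetylide 15 (not isolated), via lithium hemiaminolate 16 (not isolated)
Conditions: n-BuLi, THF, −78 °C; DMF, −78 to 0 °C; inverse quench into cold aq KH2PO4
Reagents that add atoms: N,N-dimethylformamide, CN(C)C=O
Why: Formylation of the lithium acetylide with DMF gives a hemiaminal alkoxide that releases the ynal only on the buffered acidic inverse quench, which keeps dimethylamine from adding to the ynal.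

Step 12
Reactants: 12 C7-prenyl compound; 17 ynal
Product: 19 aldol adduct (C3 silyloxy endo; C3 exo 1-hydroxy-4-methyl-4-(triethylsilyloxy)pent-2-ynyl; both carbinol epimers), via lithium enolate 18 (not isolated)
Conditions: LDA (1.15 equiv), THF, −78 °C; 17 (1.5 equiv), −78 °C; AcOH, −78 °C
Reagents that add atoms: none
Why: Kinetic deprotonation of the only ring α-hydrogen (C3–H; the isobutyryl methine is shielded by quaternary C1) gives the C2 enolate, which should add to the ynal in an aldol reaction from the exo face, syn to the one-carbon bridge, because the endo face lies under the C6–C7–C8 bridge, so the silyloxy group turns endo and C3 takes the target configuration while the carbinol configuration is irrelevant.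

Step 13
Reactants: 19 aldol adduct
Product: 20 ynone
Conditions: Dess–Martin periodinane, pyridine, CH2Cl2, 0 °C to rt
Reagents that add atoms: none
Why: Dess–Martin oxidation of the secondary propargylic alcohol removes the irrelevant carbinol stereocentre under non-basic conditions that avoid retro-aldol cleavage.

Step 14
Reactants: 20 ynone
Product: 21 (Z)-enone bis-silyl ether
Conditions: H2 (1 atm), Pd/CaCO3 poisoned with Pb(OAc)2 (Lindlar catalyst), quinoline, EtOAc, rt, stopped after one equivalent of H2
Reagents that add atoms: none
Why: Lindlar semi-hydrogenation delivers hydrogen syn to the alkyne to give the (Z)-enone, and the poisoned catalyst should leave the trisubstituted prenyl alkenes and the ketones untouched.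

Step 15
Reactants: 21 (Z)-enone bis-silyl ether
Product: 22 target
Conditions: HF·pyridine, pyridine, THF, 0 °C to rt
Reagents that add atoms: none
Why: Buffered fluoride cleavage of both triethylsilyl ethers (silyl ether deprotection) under weakly acidic conditions avoids the base-induced retro-Claisen and retro-aldol pathways open to the tricarbonyl and α-hydroxy-β-diketone units and should not isomerise the (Z)-alkene.

**Compound list**

1 | phloroisobutyrophenone, 2-methyl-1-(2,4,6-trihydroxyphenyl)propan-1-one | CC(C)C(=O)c1c(O)cc(O)cc1O | starting material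
2 | prenyl bromide, 1-bromo-3-methylbut-2-ene | CC(C)=CCBr | starting material
3 | 3-prenylphloroisobutyrophenone, 2-methyl-1-[2,4,6-trihydroxy-3-(3-methylbut-2-en-1-yl)phenyl]propan-1-one | CC(C)C(=O)c1c(O)cc(O)c(CC=C(C)C)c1O | intermediate
4 | deoxycohumulone, 2-methyl-1-[2,4,6-trihydroxy-3,5-bis(3-methylbut-2-en-1-yl)phenyl]propan-1-one | CC(C)C(=O)c1c(O)c(CC=C(C)C)c(O)c(CC=C(C)C)c1O | intermediate
5 | colupulone, 3,5-dihydroxy-2-(2-methylpropanoyl)-4,6,6-tris(3-methylbut-2-en-1-yl)cyclohexa-2,4-dien-1-one | CC(C)C(=O)C1=C(O)C(CC=C(C)C)=C(O)C(CC=C(C)C)(CC=C(C)C)C1=O | intermediate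
6 | cohulupone, 4-hydroxy-5-(2-methylpropanoyl)-2,2-bis(3-methylbut-2-en-1-yl)cyclopent-4-ene-1,3-dione | CC(C)C(=O)C1=C(O)C(=O)C(CC=C(C)C)(CC=C(C)C)C1=O | intermediate
7 | (4S)-3,4-dihydroxy-2-(2-methylpropanoyl)-5,5-bis(3-methylbut-2-en-1-yl)cyclopent-2-en-1-one | CC(C)C(=O)C1=C(O)[C@@H](O)C(CC=C(C)C)(CC=C(C)C)C1=O | intermediate
8 | (4S)-bis(triethylsilyl) derivative of 7, drawn as the C2–O enol ether; any enol ether regioisomer hydrolyses to 9 (not isolated) | CC(C)C(=O)C1=C(O[Si](CC)(CC)CC)[C@@H](O[Si](CC)(CC)CC)C(CC=C(C)C)(CC=C(C)C)C1=O | intermediate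
9 | (4S)-3-hydroxy-2-(2-methylpropanoyl)-5,5-bis(3-methylbut-2-en-1-yl)-4-(triethylsilyloxy)cyclopent-2-en-1-one | CC(C)C(=O)C1=C(O)[C@@H](O[Si](CC)(CC)CC)C(CC=C(C)C)(CC=C(C)C)C1=O | intermediate
10 | bicyclo[3.2.1]octane-2,9-dione (route labels), C1 isobutyryl, C5 prenyl, C8 gem-dimethyl, C7 iodide equatorial, C3 triethylsilyloxy exo; 1R,3S,5S,7R | I[C@@H]1C[C@]2(CC=C(C)C)C(=O)[C@@](C(=O)C(C)C)(C(=O)[C@H]2O[Si](CC)(CC)CC)C1(C)C | intermediate
11 | as 10 with equatorial allyl in place of iodine at C7; 1R,3S,5S,7R | C=CC[C@@H]1C[C@]2(CC=C(C)C)C(=O)[C@@](C(=O)C(C)C)(C(=O)[C@H]2O[Si](CC)(CC)CC)C1(C)C | intermediate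
12 | as 10 with equatorial prenyl at C7; 1R,3S,5S,7R | CC(C)=CC[C@@H]1C[C@]2(CC=C(C)C)C(=O)[C@@](C(=O)C(C)C)(C(=O)[C@H]2O[Si](CC)(CC)CC)C1(C)C | intermediate
13 | 2-methylbut-3-yn-2-ol | CC(C)(O)C#C | starting material
14 | triethyl[(2-methylbut-3-yn-2-yl)oxy]silane | CC[Si](CC)(CC)OC(C)(C)C#C | intermediate
15 | lithium acetylide of 14 (not isolated) | CC[Si](CC)(CC)OC(C)(C)C#C[Li] | intermediate
16 | lithium 1-(dimethylamino)-4-methyl-4-(triethylsilyloxy)pent-2-yn-1-olate, the DMF adduct (not isolated) | CC[Si](CC)(CC)OC(C)(C)C#CC(O[Li])N(C)C | intermediate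
17 | 4-methyl-4-(triethylsilyloxy)pent-2-ynal | CC[Si](CC)(CC)OC(C)(C)C#CC=O | intermediate
18 | lithium C2 enolate of 12, C2(OLi)=C3(OSiEt3) (not isolated) | CC(C)=CC[C@@H]1C[C@]2(CC=C(C)C)C(=O)[C@@](C(=O)C(C)C)(C(O[Li])=C2O[Si](CC)(CC)CC)C1(C)C | intermediate
19 | aldol adduct: C3 triethylsilyloxy endo, C3 exo CH(OH)–C≡C–CMe2(OSiEt3), carbinol centre undefined; ring centres 1R,3S,5S,7R | CC(C)=CC[C@@H]1C[C@]2(CC=C(C)C)C(=O)[C@@](C(=O)C(C)C)(C(=O)[C@@]2(O[Si](CC)(CC)CC)C(O)C#CC(C)(C)O[Si](CC)(CC)CC)C1(C)C | intermediate
20 | ynone: C3 exo 4-methyl-4-(triethylsilyloxy)pent-2-ynoyl, C3 triethylsilyloxy endo; 1R,3S,5S,7R | CC(C)=CC[C@@H]1C[C@]2(CC=C(C)C)C(=O)[C@@](C(=O)C(C)C)(C(=O)[C@@]2(O[Si](CC)(CC)CC)C(=O)C#CC(C)(C)O[Si](CC)(CC)CC)C1(C)C | intermediate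
21 | (Z)-enone: C3 exo (2Z)-4-methyl-4-(triethylsilyloxy)pent-2-enoyl, C3 triethylsilyloxy endo; 1R,3S,5S,7R | CC(C)=CC[C@@H]1C[C@]2(CC=C(C)C)C(=O)[C@@](C(=O)C(C)C)(C(=O)[C@@]2(O[Si](CC)(CC)CC)C(=O)/C=C\C(C)(C)O[Si](CC)(CC)CC)C1(C)C | intermediate
22 | CNP0190794.1; systematic locants: (1S,3R,5R,7S)-7-hydroxy-7-[(2Z)-4-hydroxy-4-methylpent-2-enoyl]-4,4-dimethyl-1,3-bis(3-methylbut-2-en-1-yl)-5-(2-methylpropanoyl)bicyclo[3.2.1]octane-6,8-dione (C3 hydroxyl endo, acyl exo, C7 prenyl equatorial) | CC(C)=CC[C@@H]1C[C@]2(CC=C(C)C)C(=O)[C@@](C(=O)C(C)C)(C(=O)[C@@]2(O)C(=O)/C=C\C(C)(C)O)C1(C)C | target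

**Count and risks**

Total steps: 15. Longest linear sequence: 13 (steps 1–9 and 12–15); steps 10–11 make the ynal.

Steps most likely to fail:

1. Step 7. The enol may close through oxygen onto the iodonium ion to give iodoethers that do not revert, or the two prenyl groups may be poorly discriminated. Fallback: the electrophile is changed to selenium, for which the oxygen-closed product is known to isomerise to the carbocycle under Lewis acid. Setting out from 9, N-(phenylselanyl)phthalimide with ZnI2 in CH2Cl2 should give the C7 phenylselenide F1, with the same skeleton and configuration as 10. Keck allylation of this selenide (allylSnBu3, AIBN, PhH, 80 °C) then rejoins the route at 11.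

2. Step 12. Deprotonation may occur at the isobutyryl methine, the silyl group may shift between the two oxygens, or the lithium aldolate may fragment (retro-aldol, or attack on the C9 ketone followed by retro-Claisen) before it is quenched. Fallback: the aldol is run without a free alkoxide. Setting out from 12, TMSOTf/Et3N (CH2Cl2, 0 °C) should give the C2 trimethylsilyl enol ether F2, an enediol bis-silyl ether. A BF3·OEt2-mediated Mukaiyama aldol of it with 17 at −78 °C, with aqueous work-up, returns to the route at 19.

3. Step 5. The catalyst may not turn over on the anionic trione, or may discriminate the two carbonyl faces poorly next to the quaternary carbon. Fallback: the reduction is done without a chiral reagent and the enantiomers are separated through the acidity of the enol. Setting out from 6, NaBH4 (MeOH, 0 °C) should give the racemic alcohol F3. Crystallisation with (R)-1-phenylethylamine gives the diastereomeric (R)-1-phenylethylammonium salt of the (S)-enol F4, taken from crystals or mother liquor as found, or with the other amine enantiomer. Acidification returns to the route at 7.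

Further compounds
F1 | step 7 | C7 phenylselenide analogue of 10 (PhSe equatorial at C7, C3 triethylsilyloxy exo; 1R,3S,5S,7R) | c1ccccc1[Se][C@@H]1C[C@]2(CC=C(C)C)C(=O)[C@@](C(=O)C(C)C)(C(=O)[C@H]2O[Si](CC)(CC)CC)C1(C)C
F2 | step 12 | C2 trimethylsilyl enol ether of 12, C2(OSiMe3)=C3(OSiEt3) | CC(C)=CC[C@@H]1C[C@]2(CC=C(C)C)C(=O)[C@@](C(=O)C(C)C)(C(O[Si](C)(C)C)=C2O[Si](CC)(CC)CC)C1(C)C
F3 | step 5 | racemic 3,4-dihydroxy-2-(2-methylpropanoyl)-5,5-bis(3-methylbut-2-en-1-yl)cyclopent-2-en-1-one | CC(C)C(=O)C1=C(O)C(O)C(CC=C(C)C)(CC=C(C)C)C1=O
F4 | step 5 | (R)-1-phenylethylammonium enolate of (S)-alcohol 7 | CC(C)C(=O)C1=C([O-])[C@@H](O)C(CC=C(C)C)(CC=C(C)C)C1=O.C[C@@H]([NH3+])c1ccccc1
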